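**Plan**

- Locants C1–C30 are the atom positions of the target SMILES (ring A = δ-lactone; ring B = cyclohexane C9–C10–C11–C12–C26–C27). The enabling feature is the quaternary bridgehead C22: it carries the oxidised carbon C21 and is bonded to C17, the α-carbon of carboxyl C18. C21–C22–C17–C18 is thus the vinyl/carboxyl pattern left by an ester-enolate [3,3] shift, with C22 as allyl terminus and C17 as enolate carbon.
- Cuts, in retrosynthetic order: C27–CH3; ring A at C7=C8, O4–C5 and C9–C2; O20–C21 (C21 traced back to a vinyl group); C17–C22 (traded for the allylic C–O bond of a ten-membered lactone); the lactone C18–O bond; C14–C16; C12–C13 and C23–C30; C25–C26 and C12–C22.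
- Forward: ring B (cyclohexenone) → cyclopentane (cis-hydrindane) → three-carbon bridge (bicyclo[3.2.1]octane-2,8-dione) → temporary seven-membered tether lactone that fixes the C22 alkene geometry → bridged ten-membered allylic lactone → ring contraction to the bicyclo[2.2.2]octane → γ-lactone → ring A → C27 carbinol.
- Stereochemistry: C12 from a rhodium/(R)-BINAP conjugate addition; C26, C23 and C14 by substrate control on the cis-fused and bridged bicycles; C22 from the C14 tether and C17 from the alkene geometry; C9 by axial attack on the ring B dienolate; C27 by equatorial methyl delivery anti to the cage.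

Key step: step 19

Remark: ring B of the cage intermediates is taken to sit in the only chair the cis ring fusion allows (C22 axial on C12, H26 axial); the facial arguments at C9 and C27 rest on this assumption.

**Route**

Step 1
Reactants: 1 3-bromobut-3-en-1-ol
Product: 2 2-bromo-4-chlorobut-1-ene
Conditions: PPh3, N-chlorosuccinimide, CH2Cl2, 0 °C to rt
Reagents that add atoms: N-chlorosuccinimide, O=C1CCC(=O)N1Cl
Why: Appel-type chlorination of the primary alcohol should be clean because the vinyl bromide is inert to the oxyphosphonium intermediate.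

Step 2
Reactants: 2 2-bromo-4-chlorobut-1-ene
Product: 3 2-(4-chlorobut-1-en-2-yl)-4,4,5,5-tetramethyl-1,3,2-dioxaborolane
Conditions: bis(pinacolato)diboron, PdCl2(PPh3)2, PPh3, KOPh, toluene, 50 °C
Reagents that add atoms: bis(pinacolato)diboron, CC1(C)OB(OC1(C)C)B1OC(C)(C)C(C)(C)O1
Why: Miyaura borylation of a 1-alkenyl bromide, in which oxidative addition should occur only at the sp2 C–Br bond and leave the primary alkyl chloride for step 4.

Step 3
Reactants: 4 cyclohex-2-en-1-one; 3 2-(4-chlorobut-1-en-2-yl)-4,4,5,5-tetramethyl-1,3,2-dioxaborolane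
Product: 5 (R)-3-(4-chlorobut-1-en-2-yl)cyclohexan-1-one
Conditions: [RhCl(C2H4)2]2 (cat.), (R)-BINAP, KOH (aq.), 1,4-dioxane, 40 °C
Reagents that add atoms: none
Why: Hayashi–Miyaura rhodium-catalysed asymmetric 1,4-addition of an alkenylboron reagent; by the established sense of induction ((S)-BINAP gives (S)-3-substituted cyclohexanones) the (R)-ligand should set C12 as (R), the only centre not derived from the substrate.

Step 4
Reactants: 5 (R)-3-(4-chlorobut-1-en-2-yl)cyclohexan-1-one
Product: 6 (3aR,7aR)-1-methylideneoctahydro-4H-inden-4-one (cis-fused; C27 ketone; C22 methylidene)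
Conditions: t-BuOK, t-BuOH–THF, 25 °C
Reagents that add atoms: none
Why: Intramolecular enolate alkylation (5-exo-tet) under equilibrating conditions, in which only the C26 enolate can close a five-membered ring, so the cis ring fusion sets C26 relative to C12.

Step 5
Reactants: 6 (3aR,7aR)-1-methylideneoctahydro-4H-inden-4-one
Product: 7 cis-fused 1-methylideneoctahydro-1H-inden-4-ol with the C27 hydroxyl cis to the C26–C25 bond
Conditions: LiBH(s-Bu)3, THF, −78 °C; H2O
Reagents that add atoms: none
Why: Hindered-hydride reduction from the convex face of the cis-hydrindanone should place the hydroxyl on the concave face; this centre is temporary (re-oxidised in step 21) and later anchors the tether of step 15.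

Step 6
Reactants: 7 cis-fused 1-methylideneoctahydro-1H-inden-4-ol
Product: 8 tert-butyldimethylsilyl ether of 7
Conditions: TBSOTf, 2,6-lutidine, CH2Cl2, 0 °C
Reagents that add atoms: tert-butyldimethylsilyl trifluoromethanesulfonate, CC(C)(C)[Si](C)(C)OS(=O)(=O)C(F)(F)F
Why: Silyl triflate silylation of a hindered secondary alcohol, giving an ether that survives the enolate, hydride and oxidation steps that follow.

Step 7
Reactants: 8 tert-butyldimethylsilyl ether of 7
Product: 10 cis-fused 4-(tert-butyldimethylsilyloxy)octahydro-1H-inden-1-one (C22 ketone), via ozonide 9 (not isolated)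
Conditions: O3, CH2Cl2, −78 °C; Me2S, −78 °C to rt
Reagents that add atoms: ozone, [O-][O+]=O
Why: Ozonolysis of the 1,1-disubstituted alkene with reductive work-up unveils the C22 ketone without touching any stereocentre.

Step 8
Reactants: 10 cis-fused 4-(tert-butyldimethylsilyloxy)octahydro-1H-inden-1-one
Product: 14 C23-methylidene ketone, via lithium enolate 11 (not isolated), via Mannich base 12 (not isolated), via methiodide 13 (not isolated)
Conditions: LiN(i-Pr)2, THF, −78 °C; CH2=NMe2+ I−, −78 to 0 °C; MeI, CH2Cl2; NaHCO3 (aq.)
Reagents that add atoms: N,N-dimethylmethyleneiminium iodide, C=[N+](C)C.[I-]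
Why: Kinetic deprotonation takes the C23 methylene and not the C12 methine, and the Mannich reaction followed by quaternisation and Hofmann-type elimination gives the α-methylene ketone without epimerising C12.

Step 9
Reactants: 14 C23-methylidene ketone; 15 methacrolein
Product: 17 C23 aldol adduct (C23 quaternary; methyl C24 and 1-hydroxy-2-methylallyl group; carbinol epimers), via lithium enolate 16 (not isolated)
Conditions: LiBH(s-Bu)3, THF, −78 °C; then 15, −78 °C; H2O
Reagents that add atoms: none
Why: Conjugate reduction generates the C22–C23 enolate regiospecifically (the methylene becomes methyl C24) and its aldol addition to the aldehyde from the convex face, anti to the C26–C27 bond and its silyloxy group, sets C23 with the new chain on the side of H12 and H26.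

Step 10
Reactants: 17 C23 aldol adduct
Product: 18 C23 methacryloyl ketone (C22,C30 enedione)
Conditions: Dess–Martin periodinane, CH2Cl2, 0 °C to rt
Reagents that add atoms: none
Why: Dess–Martin oxidation of the allylic carbinol removes the epimeric centre and gives the enone acceptor; C23 is quaternary and cannot epimerise.

Step 11
Reactants: 18 C23 methacryloyl ketone
Product: 19 ring B-fused bicyclo[3.2.1]octane-2,8-dione (C22 and C30 ketones; C14 methyl exo; C27 silyl ether)
Conditions: KN(SiMe3)2 (0.2 equiv), THF, −78 to 0 °C
Reagents that add atoms: none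
Why: Intramolecular Michael addition (6-endo-trig) of the C12 enolate to the methacryloyl CH2 (C13) on the face that carries the acyl group re-sets C12 as a quaternary centre with the configuration relayed from C26 through C23; a non-nucleophilic base avoids retro-Claisen cleavage, and protonation leaves the C14 methyl exo.

Step 12
Reactants: 19 ring B-fused bicyclo[3.2.1]octane-2,8-dione; 20 tert-butyl acrylate
Product: 21 C14 Michael adduct (tert-butyl propanoate chain on C14 syn to C22)
Conditions: KN(SiMe3)2 (0.2 equiv), THF, −78 to −20 °C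
Reagents that add atoms: none
Why: Michael addition at C14, the only enolisable carbon, with the acrylate entering from the exo face (syn to the one-carbon bridge C22, away from the C25–C26 bridge), which sets C14 and points the chain at C22.

Step 13
Reactants: 21 C14 Michael adduct
Product: 22 C27 alcohol of 21 (may equilibrate with its C22 hemiketal)
Conditions: HF·pyridine, THF, 0 °C to rt
Reagents that add atoms: none
Why: Fluoride-mediated silyl ether cleavage under acidic conditions, which leaves the tert-butyl ester intact and avoids an alkoxide that could open the non-enolisable 1,3-diketone.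

Step 14
Reactants: 22 C27 alcohol of 21; 23 diethylphosphonoacetic acid
Product: 24 C27 diethylphosphonoacetate
Conditions: DCC, DMAP (cat.), CH2Cl2, 0 °C to rt
Reagents that add atoms: none
Why: Steglich esterification of the open hydroxy-ketone form under near-neutral conditions installs the phosphonate on the oxygen that lies 1,3-diaxial to C22.

Step 15
Reactants: 24 C27 diethylphosphonoacetate
Product: 25 seven-membered α,β-unsaturated lactone (C27–O–C(=O)–CH=C22; ester carbon cis to C12)
Conditions: LiCl, DBU, MeCN, rt to 50 °C
Reagents that add atoms: none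
Why: Intramolecular Horner–Wadsworth–Emmons olefination (Masamune–Roush conditions), in which the tether brings the stabilised anion to the shielded bridging ketone and the seven-membered ring forces the new carbonyl-bearing carbon cis to C12, fixing the alkene geometry that step 19 needs.

Step 16
Reactants: 25 seven-membered α,β-unsaturated lactone
Product: 27 allylic diol (CH2OH on the C22 alkene cis to C12; C27 hydroxyl free), via hydroxy enal 26 (not isolated)
Conditions: i-Bu2AlH, CH2Cl2, −78 °C; MeOH; NaBH4, CeCl3·7H2O, −78 to −40 °C
Reagents that add atoms: none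
Why: Partial reduction of the lactone to the ring-opened hydroxy enal followed by Luche 1,2-reduction should give the allylic alcohol while sparing the tert-butyl ester and ketone C30, which lies between two quaternary carbons.

Step 17
Reactants: 27 allylic diol
Product: 28 seco acid (C18 carboxylic acid; allylic diol)
Conditions: 85% aq. H3PO4, toluene, rt
Reagents that add atoms: none
Why: Acid-mediated tert-butyl ester cleavage through the tert-butyl cation; the allylic alcohol should survive because ionisation would place cationic character on the bridging carbon C22.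

Step 18
Reactants: 28 seco acid
Product: 29 bridged ten-membered allylic lactone (C18(=O)–O–CH2–CH=C22 spanning C14 and C22; C27 hydroxyl free)
Conditions: 2-methyl-6-nitrobenzoic anhydride, DMAP, toluene (2 mM), slow addition, rt to 60 °C
Reagents that add atoms: none
Why: Shiina macrolactonisation at high dilution, in which the exo C14 chain and the primary allylic alcohol are both held above C22 by the bicycle, while the axial secondary C27 hydroxyl is too hindered and wrongly placed to compete.

Step 19
Reactants: 29 bridged ten-membered allylic lactone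
Product: 32 C22-vinyl bicyclo[2.2.2]octane C18 carboxylic acid (C27 hydroxyl free), via silyl ketene acetal 30 (not isolated), via silyl ester 31 (not isolated)
Conditions: LiN(i-Pr)2 (3 equiv), Me3SiCl–Et3N, THF, −78 °C; then 65 °C; 1 M HCl
Reagents that add atoms: none
Why: Proposed new method: the lactone enolate is trapped as its trimethylsilyl ketene acetal (the C27 hydroxyl is silylated in passing and ketone C30 has no α-hydrogen), and the six atoms C17=C18–O–CH2–CH=C22 undergo a concerted [3,3]-sigmatropic shift that forms C17–C22 and breaks the allylic C–O bond; the closest known reaction type is the Ireland–Claisen ring contraction of macrocyclic allylic lactones to carbocycles with vicinal vinyl and carboxyl groups, which has not been run across a bridged bicycle or onto an alkene terminus flanked by two quaternary carbons. The ten-membered ring contracts transannularly to the six-membered carbocycle C14–C16–C17–C22–C23–C30 through an array imposed by the tether, which completes the bicyclo[2.2.2]octane. C22 is controlled by the tether: C17 hangs from C14 on the three-carbon bridge and can reach only the alkene face turned to that bridge, so the vinyl group (future C21) ends on the bridgehead axis. C17 is controlled by the alkene geometry fixed in step 15: with the CH2–O arm cis to C12, C18 must lie on the C12 side of the new bond, and only the ketene acetal with C16 anti to the ring oxygen can reach C22, the other geometry simply returning lactone on hydrolysis. The step needs enolisation at C17 alone and a pericyclic rather than an elimination pathway, which the absence of any other enolisable carbonyl and the internal silyl quench at −78 °C should secure. Aqueous acid then cleaves the silyl ester and silyl ether.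

Step 20
Reactants: 32 C22-vinyl bicyclo[2.2.2]octane C18 carboxylic acid
Product: 35 γ-lactone alcohol (C18(=O)–O20–C21 lactone; C27 hydroxyl), via ozonide 33 (not isolated), via hydroxy acid 34 (not isolated)
Conditions: O3, CH2Cl2, −78 °C; NaBH4, MeOH, −78 to 0 °C; 1 M HCl, rt
Reagents that add atoms: ozone, [O-][O+]=O
Why: Ozonolysis of the vinyl group, hydride reduction of the ozonide to the C21 primary alcohol and acid-catalysed lactonisation onto C18 (5-exo-trig) close the γ-lactone, while ketone C30 is too hindered for NaBH4 at low temperature.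

Step 21
Reactants: 35 γ-lactone alcohol
Product: 36 γ-lactone diketone (C27 and C30 ketones)
Conditions: Dess–Martin periodinane, CH2Cl2, rt
Reagents that add atoms: none
Why: Dess–Martin oxidation returns the ring B ketone and erases the temporary C27 stereocentre.

Step 22
Reactants: 36 γ-lactone diketone; 37 acetaldehyde
Product: 39 C9 aldol adduct (1-hydroxyethyl group on C9; epimers), via lithium enolate 38 (not isolated)
Conditions: LiN(i-Pr)2, THF, −78 °C; then 37; H2O
Reagents that add atoms: none
Why: Kinetic enolisation takes the C9 methylene (C26 is a cage methine and the lactone α-CH is far less acidic) and aldol addition to acetaldehyde brings in C8.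

Step 23
Reactants: 39 C9 aldol adduct
Product: 41 (E)-C9-ethylidene ketone, via mesylate 40 (not isolated)
Conditions: MsCl, Et3N, CH2Cl2, 0 °C; DBU, rt
Reagents that add atoms: none
Why: Mesylation and E1cB elimination give the conjugated (E)-enone, removing both epimeric centres of 39.

Step 24
Reactants: 41 (E)-C9-ethylidene ketone; 42 acetone; 43 acryloyl chloride
Product: 47 C9-vinyl ketone carrying the C2 acrylate (C9 quaternary: vinyl equatorial, CMe2–O–acryloyl axial), via lithium dienolate 44 (not isolated), via cerium dienolate 45 (not isolated), via cerium aldolate 46 (not isolated)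
Conditions: LiN(i-Pr)2, HMPA, THF, −78 to −30 °C; CeCl3, −78 °C; 42; 43, −78 to 0 °C
Reagents that add atoms: none
Why: γ-Deprotonation gives the extended dienolate, whose cerium derivative should add to acetone at the α-carbon C9 (organocerium aldol, which suppresses proton transfer and retro-aldol); attack is axial, on the ring B face where only H11 and H26 are 1,3-diaxial, so C2 ends axial and the vinyl group equatorial as the target requires, and the aldolate is trapped by O-acylation before it can revert.

Step 25
Reactants: 47 C9-vinyl ketone carrying the C2 acrylate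
Product: 48 spiro-lactone ketone (ring A closed; C27 ketone)
Conditions: second-generation Grubbs catalyst (10 mol%), toluene, 80 °C
Reagents that add atoms: none
Why: Ring-closing metathesis of the acrylate with the C9 vinyl group closes ring A as the α,β-unsaturated δ-lactone (C7=C8) and releases ethene.

Step 26
Reactants: 48 spiro-lactone ketone
Product: 49 CNP0222978.4 (target)
Conditions: MeMgBr, CeCl3, THF, −78 °C
Reagents that add atoms: methylmagnesium bromide, C[Mg]Br
Why: Organocerium 1,2-addition should select the C27 ketone over the two lactones and over ketone C30 (shielded by two quaternary neighbours); the axial trajectory is blocked by the 1,3-diaxial cage carbon C22, so equatorial attack gives the axial hydroxyl syn to C22 and the equatorial methyl, as in the target.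

**Compound list**

1 | 3-bromobut-3-en-1-ol | OCCC(Br)=C | starting material
2 | 2-bromo-4-chlorobut-1-ene | ClCCC(Br)=C | intermediate
3 | 2-(4-chlorobut-1-en-2-yl)-4,4,5,5-tetramethyl-1,3,2-dioxaborolane | C=C(CCCl)B1OC(C)(C)C(C)(C)O1 | intermediate
4 | cyclohex-2-en-1-one | O=C1C=CCCC1 | starting material
5 | (R)-3-(4-chlorobut-1-en-2-yl)cyclohexan-1-one | O=C1CCC[C@H](C1)C(=C)CCCl | intermediate
6 | (3aR,7aR)-1-methylideneoctahydro-4H-inden-4-one (cis-fused) | O=C2CCC[C@H]4C(=C)CC[C@@H]24 | intermediate
7 | cis-fused 1-methylideneoctahydro-1H-inden-4-ol, C27 hydroxyl cis to the C26–C25 bond | O[C@H]2CCC[C@H]4C(=C)CC[C@@H]24 | intermediate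
8 | tert-butyldimethylsilyl ether of 7 | CC(C)(C)[Si](C)(C)O[C@H]2CCC[C@H]4C(=C)CC[C@@H]24 | intermediate
9 | spiro ozonide (1,2,4-trioxolane at C22) of 8 | CC(C)(C)[Si](C)(C)O[C@H]2CCC[C@H]4C5(OCOO5)CC[C@@H]24 | intermediate
10 | cis-fused 4-(tert-butyldimethylsilyloxy)octahydro-1H-inden-1-one | CC(C)(C)[Si](C)(C)O[C@H]2CCC[C@H]4C(=O)CC[C@@H]24 | intermediate
11 | lithium enolate of 10 (C22=C23) | CC(C)(C)[Si](C)(C)O[C@H]2CCC[C@H]4C(O[Li])=CC[C@@H]24 | intermediate
12 | C23 dimethylaminomethyl ketone (Mannich base) | CC(C)(C)[Si](C)(C)O[C@H]2CCC[C@H]4C(=O)C(CN(C)C)C[C@@H]24 | intermediate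
13 | trimethylammonium iodide of 12 | CC(C)(C)[Si](C)(C)O[C@H]2CCC[C@H]4C(=O)C(C[N+](C)(C)C)C[C@@H]24.[I-] | intermediate
14 | C23-methylidene ketone | CC(C)(C)[Si](C)(C)O[C@H]2CCC[C@H]4C(=O)C(=C)C[C@@H]24 | intermediate
15 | methacrolein (2-methylprop-2-enal) | CC(=C)C=O | starting material
16 | lithium enolate C22(OLi)=C23(CH3) | CC(C)(C)[Si](C)(C)O[C@H]2CCC[C@H]4C(O[Li])=C(C)C[C@@H]24 | intermediate
17 | C23 aldol adduct (methyl and 1-hydroxy-2-methylallyl on C23; carbinol epimers) | CC(C)(C)[Si](C)(C)O[C@H]2CCC[C@H]4C(=O)[C@](C)(C(O)C(C)=C)C[C@@H]24 | intermediate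
18 | C23 methacryloyl ketone | CC(C)(C)[Si](C)(C)O[C@H]2CCC[C@H]4C(=O)[C@](C)(C(=O)C(C)=C)C[C@@H]24 | intermediate
19 | ring B-fused bicyclo[3.2.1]octane-2,8-dione, C14 methyl exo, C27 silyl ether | CC(C)(C)[Si](C)(C)O[C@H]2CCC[C@@]34C[C@@H](C)C(=O)[C@](C)(C[C@@H]24)C3=O | intermediate
20 | tert-butyl acrylate | C=CC(=O)OC(C)(C)C | starting material
21 | C14 Michael adduct (tert-butyl propanoate chain syn to C22) | CC(C)(C)[Si](C)(C)O[C@H]2CCC[C@@]34C[C@@](C)(CCC(=O)OC(C)(C)C)C(=O)[C@](C)(C[C@@H]24)C3=O | intermediate
22 | C27 alcohol of 21 | O[C@H]2CCC[C@@]34C[C@@](C)(CCC(=O)OC(C)(C)C)C(=O)[C@](C)(C[C@@H]24)C3=O | intermediate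
23 | diethylphosphonoacetic acid | CCOP(=O)(OCC)CC(=O)O | starting material
24 | C27 diethylphosphonoacetate | CCOP(=O)(OCC)CC(=O)O[C@H]2CCC[C@@]34C[C@@](C)(CCC(=O)OC(C)(C)C)C(=O)[C@](C)(C[C@@H]24)C3=O | intermediate
25 | seven-membered unsaturated lactone C27–O–C(=O)–CH=C22 | O1[C@H]2CCC[C@@]34C[C@@](C)(CCC(=O)OC(C)(C)C)C(=O)[C@](C)(C[C@@H]24)/C3=C/C1=O | intermediate
26 | hydroxy enal (ring-opened lactol) | O[C@H]2CCC[C@@]34C[C@@](C)(CCC(=O)OC(C)(C)C)C(=O)[C@](C)(C[C@@H]24)/C3=C/C=O | intermediate
27 | allylic diol, tert-butyl ester | O[C@H]2CCC[C@@]34C[C@@](C)(CCC(=O)OC(C)(C)C)C(=O)[C@](C)(C[C@@H]24)/C3=C/CO | intermediate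
28 | seco acid | O[C@H]2CCC[C@@]34C[C@@](C)(CCC(=O)O)C(=O)[C@](C)(C[C@@H]24)/C3=C/CO | intermediate
29 | bridged ten-membered allylic lactone (C27 hydroxyl) | O[C@H]2CCC[C@@]34C[C@@]5(C)CCC(=O)OC/C=C3/[C@@](C)(C[C@@H]24)C5=O | intermediate
30 | trimethylsilyl ketene acetal of 29 (C27 trimethylsilyl ether) | C[Si](C)(C)O[C@H]2CCC[C@@]34C[C@@]5(C)C/C=C(\O[Si](C)(C)C)OC/C=C3/[C@@](C)(C[C@@H]24)C5=O | intermediate
31 | trimethylsilyl ester and ether of 32 | C[Si](C)(C)O[C@H]2CCC[C@@]34C[C@@]5(C)C[C@@H](C(=O)O[Si](C)(C)C)[C@]3(C=C)[C@@](C)(C[C@@H]24)C5=O | intermediate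
32 | C22-vinyl bicyclo[2.2.2]octane C18 carboxylic acid (C27 hydroxyl) | O[C@H]2CCC[C@@]34C[C@@]5(C)C[C@@H](C(=O)O)[C@]3(C=C)[C@@](C)(C[C@@H]24)C5=O | intermediate
33 | ozonide of 32 | O[C@H]2CCC[C@@]34C[C@@]5(C)C[C@@H](C(=O)O)[C@]3(C6OCOO6)[C@@](C)(C[C@@H]24)C5=O | intermediate
34 | C21 hydroxy acid | O[C@H]2CCC[C@@]34C[C@@]5(C)C[C@@H](C(=O)O)[C@]3(CO)[C@@](C)(C[C@@H]24)C5=O | intermediate
35 | γ-lactone alcohol | O[C@H]2CCC[C@@]34C[C@@]5(C)C[C@H]6C(=O)OC[C@]63[C@@](C)(C[C@@H]24)C5=O | intermediate
36 | γ-lactone diketone | O=C2CCC[C@@]34C[C@@]5(C)C[C@H]6C(=O)OC[C@]63[C@@](C)(C[C@@H]24)C5=O | intermediate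
37 | acetaldehyde | CC=O | starting material
38 | lithium enolate of 36 (C27=C9) | [Li]OC2=CCC[C@@]34C[C@@]5(C)C[C@H]6C(=O)OC[C@]63[C@@](C)(C[C@@H]24)C5=O | intermediate
39 | C9 aldol adduct (epimers at C9 and carbinol) | O=C2C(C(C)O)CC[C@@]34C[C@@]5(C)C[C@H]6C(=O)OC[C@]63[C@@](C)(C[C@@H]24)C5=O | intermediate
40 | mesylate of 39 | O=C2C(C(C)OS(C)(=O)=O)CC[C@@]34C[C@@]5(C)C[C@H]6C(=O)OC[C@]63[C@@](C)(C[C@@H]24)C5=O | intermediate
41 | (E)-C9-ethylidene ketone | O=C2/C(=C/C)CC[C@@]34C[C@@]5(C)C[C@H]6C(=O)OC[C@]63[C@@](C)(C[C@@H]24)C5=O | intermediate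
42 | acetone | CC(C)=O | starting material
43 | acryloyl chloride | C=CC(=O)Cl | starting material
44 | lithium dienolate of 41 | [Li]OC2=C(C=C)CC[C@@]34C[C@@]5(C)C[C@H]6C(=O)OC[C@]63[C@@](C)(C[C@@H]24)C5=O | intermediate
45 | dichlorocerium dienolate | Cl[Ce](Cl)OC2=C(C=C)CC[C@@]34C[C@@]5(C)C[C@H]6C(=O)OC[C@]63[C@@](C)(C[C@@H]24)C5=O | intermediate
46 | dichlorocerium aldolate (C9 quaternary) | O=C2[C@](C=C)(C(C)(C)O[Ce](Cl)Cl)CC[C@@]34C[C@@]5(C)C[C@H]6C(=O)OC[C@]63[C@@](C)(C[C@@H]24)C5=O | intermediate
47 | C9-vinyl ketone with C2 acrylate | O=C2[C@](C=C)(C(C)(C)OC(=O)C=C)CC[C@@]34C[C@@]5(C)C[C@H]6C(=O)OC[C@]63[C@@](C)(C[C@@H]24)C5=O | intermediate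
48 | spiro-lactone ketone (ring A closed, C27 ketone) | O=C2[C@@]7(C=CC(=O)OC7(C)C)CC[C@@]34C[C@@]5(C)C[C@H]6C(=O)OC[C@]63[C@@](C)(C[C@@H]24)C5=O | intermediate
49 | CNP0222978.4 | CC1(C)OC(=O)C=C[C@]12CC[C@@]13C[C@@]4(C)C[C@H]5C(=O)OC[C@]51[C@@](C)(C[C@H]3[C@@]2(C)O)C4=O | target

**Totals and risks**

Total step count: 26. Longest linear sequence: 26 steps (1 to 49); compounds 4, 15, 20, 23, 37, 42 and 43 enter as single reagents along this line.

Steps most likely to fail:

Step 19. The silyl ketene acetal may be unable to fold into the [3,3] array across the bicycle, so that lactone is simply recovered, or the allylic carboxylate may ionise or eliminate at the temperature needed. The fallback leaves the macrocycle aside, starts from diol 27 and uses an intramolecular SN2′ enolate alkylation, a known way to close a six-membered ring onto a vinyl-bearing carbon. The primary allylic alcohol is converted into the allylic chloride F1 (MsCl, LiCl, 2,4,6-collidine), the C27 hydroxyl is capped as its trimethylsilyl ether F2 (Me3SiCl, imidazole), and KN(SiMe3)2 generates the tert-butyl ester enolate, which attacks C22 in a 6-exo SN2′ sense from the only face the C14 tether reaches and expels chloride to give the vinyl tert-butyl ester F3. C17 is not fixed by a concerted transition state here and would be set by separation of the epimers with re-enolisation of the unwanted one. Aqueous H3PO4 then removes the tert-butyl and silyl groups and the route is rejoined at acid 32.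

Step 24. Proton transfer from acetone to the hindered dienolate, reversal of the congested aldolate before acylation, or attack through the γ-carbon may all erode the step. The fallback starts from 41 and builds C2 in stages with better electrophiles. The same dienolate adds to acetaldehyde at C9 to give the secondary aldol F4; Dess–Martin oxidation gives the C9 acetyl diketone F5; MeMgBr/CeCl3 (two equivalents) adds to both ketones to give the diol F6, which also sets C27 by equatorial attack; the exocyclic C2 alkoxide, less hindered than the axial C27 one, is acylated with acryloyl chloride (KN(SiMe3)2) to give the acrylate F7; ring-closing metathesis then gives 49 directly, bypassing 47 and 48.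

Step 15. The stabilised phosphonate anion may fail to add to the doubly neopentyl bridging ketone, or the free alcohol 22 may be lost beforehand through hemiketal formation and retro-Claisen opening. The fallback starts from the silyl ether 21 and olefinates intermolecularly by Peterson reaction with lithiated ethyl (trimethylsilyl)acetate, giving the ethyl enoate F8 as a mixture of alkene isomers. HF·pyridine followed by a trace of acid removes the silyl group, and only the isomer with the ester cis to C12 can lactonise onto the C27 hydroxyl, which returns 25; the other isomer is recycled by photochemical alkene isomerisation.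

**Further compounds**

F1 | step 19 | allylic chloride from diol 27 | O[C@H]2CCC[C@@]34C[C@@](C)(CCC(=O)OC(C)(C)C)C(=O)[C@](C)(C[C@@H]24)/C3=C/CCl
F2 | step 19 | C27 trimethylsilyl ether of F1 | C[Si](C)(C)O[C@H]2CCC[C@@]34C[C@@](C)(CCC(=O)OC(C)(C)C)C(=O)[C@](C)(C[C@@H]24)/C3=C/CCl
F3 | step 19 | C22-vinyl bicyclo[2.2.2]octane C18 tert-butyl ester, C27 trimethylsilyl ether | C[Si](C)(C)O[C@H]2CCC[C@@]34C[C@@]5(C)C[C@@H](C(=O)OC(C)(C)C)[C@]3(C=C)[C@@](C)(C[C@@H]24)C5=O
F4 | step 24 | C9-vinyl C9-(1-hydroxyethyl) ketone (carbinol epimers) | O=C2[C@](C=C)(C(C)O)CC[C@@]34C[C@@]5(C)C[C@H]6C(=O)OC[C@]63[C@@](C)(C[C@@H]24)C5=O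
F5 | step 24 | C9-vinyl C9-acetyl diketone | O=C2[C@](C=C)(C(C)=O)CC[C@@]34C[C@@]5(C)C[C@H]6C(=O)OC[C@]63[C@@](C)(C[C@@H]24)C5=O
F6 | step 24 | C27/C2 diol with C9 vinyl | C[C@]2(O)[C@](C=C)(C(C)(C)O)CC[C@@]34C[C@@]5(C)C[C@H]6C(=O)OC[C@]63[C@@](C)(C[C@@H]24)C5=O
F7 | step 24 | C2 acrylate of F6 | C[C@]2(O)[C@](C=C)(C(C)(C)OC(=O)C=C)CC[C@@]34C[C@@]5(C)C[C@H]6C(=O)OC[C@]63[C@@](C)(C[C@@H]24)C5=O
F8 | step 15 | C22 ethoxycarbonylmethylidene derivative of 21 (alkene isomers) | CC(C)(C)[Si](C)(C)O[C@H]2CCC[C@@]34C[C@@](C)(CCC(=O)OC(C)(C)C)C(=O)[C@](C)(C[C@@H]24)C3=CC(=O)OCC
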